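Atom labels follow the flavone numbering of the target (O1, C2, C3, C4, C4a, C5–C8, C8a; piperidine N1′, C2′–C6′) and are kept for every intermediate. Compound numbers are those of the list after the steps.

## Analysis of the target

The target 14 is a flavone: benzenoid ring A is fused to pyranone ring C (O1, C2 with phenyl ring B, C3, C4=O), and carries a methoxy group on C5, a free hydroxyl on C7 and a 1-methylpiperidin-2-yl ring on C8. Ring A is substituted everywhere except C6, so C8 lies between O7 and the ring oxygen O1 on C8a and is the most crowded position of an electron-rich arene. The only stereocentre is C2′, (R)-configured, benzylic and alpha to nitrogen; with no second stereocentre to relay from, its absolute configuration must come from a catalyst, an auxiliary or the chiral pool. C2′ is also the carbon of a phenolic Mannich base: with the C7 hydroxyl free and the nitrogen basic, reversible cleavage of C2′–N or of C8–C2′ can erase the configuration. The centre is therefore safest while nitrogen is acylated, or fully protonated, or while the phenol is fully deprotonated. Further sensitive points are the pyranone ring (opened by strong nucleophiles, reduced by hydride), the need to keep O5 methylated while O7 is free, and the amphoteric amino-phenol. The hard part is the C8–C2′ bond, which joins an sp3 stereocentre to that hindered position with control of absolute configuration. The plan rests on the relationship of O7, N1′ and the N-methyl carbon: a carbonyl group bridging O7 and N1′ places a C2′–H bond of a plain piperidine next to C8, and hydride reduction of that bridge leaves exactly the C7 phenol and the N–CH3 group. In addition, ring A before annulation of ring C is symmetric about the C8···C5 axis, so O7 and O1 need not be told apart.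

## Retrosynthetic reasoning

Target 14 to diketone 13: the O1–C2 bond of the pyranone is cut first. Ring C tolerates neither hydride nor organometallic reagents, so it is best made last. The forward reaction is an acid-catalysed cyclodehydration, and only the C8a hydroxyl is ortho to the diketone chain, so no regiochemical question arises.

Diketone 13 to acetophenone 10 and benzoyl chloride 11: the C2–C3 bond is cut, which removes C2 and ring B as one commercial acyl unit. The forward reaction has to acylate the methyl ketone on carbon in the presence of two free phenols. This is done on the trilithium enolate 12, so that no oxygen protection and no deprotection are needed.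

Acetophenone 10 to aminoresorcinol 8: the C4a–C4 bond is cut. In 8 the two free ring positions are equivalent, both flanked by a hydroxyl and the methoxy group, so a single C-acetylation can give only the required substitution pattern. The forward reaction is a Friedel–Crafts acetylation that passes through the boron chelate 9.

Aminoresorcinol 8 to tricyclic carbamate 7: no skeletal bond is cut here. The N–CH3 group and the O7–H bond are traced back to one N–C(=O)–O7 unit, and the second phenol to a spectator carbamate. The forward reaction is a hydride reduction that converts the bridge carbon into the methyl group. What is gained is that in 7 the nitrogen is non-basic and the benzylic centre cannot ionise.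

Tricyclic carbamate 7 to aryl bromide 6: this is the strategic cut, C8–C2′. It is the only bond that joins the aromatic and the alicyclic halves, and it is the bond at the stereocentre. Cutting elsewhere (a C–N closure of the piperidine, or addition of a hindered aryl metal to a chiral imine) would need a separate auxiliary and more steps. Cutting here leaves a symmetric precursor in which two identical carbamates flank one bromine atom. The forward reaction has to replace one of the two enantiotopic alpha hydrogens of a piperidine by C8 and close the oxazinone in the same event.

Aryl bromide 6 to bis-carbamate 3 and bromine donor 4, then to 5-methoxyresorcinol 1 and carbamoyl chloride 2: the C8–Br bond is made by deprotonation between the two carbamates (aryllithium 5) and bromine transfer from 4. The two O–C(=O) bonds come from double acylation of 1 with 2. Both carbamates are alike, so no monoprotection is needed, and the piperidine that ends up in the target is introduced as the amine part of the directing group.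

## Alternatives that were turned down

Alternative 1: Ring A is taken apart at C8–C8a and C4a–C5, so that rings C and B arrive as a phenylpyranone and C5–C8 arrive as an oxygenated diene that already carries the piperidine.
- Forward key step: the ketene-acetal diene A2 (a Brassard-type 1,1-dimethoxy-3-silyloxydiene, made by double enol silylation of beta-keto ester A1) would add across the sulfinyl-bearing C=C bond of pyranone A3. Loss of the sulfinyl group as a sulfenic acid, of one methoxy group and of silicon would aromatise the adduct to the N-Boc flavone A4.
- For it: the route is convergent, the 5-methoxy/7-hydroxy pattern is written into the diene, and the sulfinyl group fixes the orientation of the addition. C2′ comes from the chiral pool, so on absolute configuration it is stronger than the chosen route, whose stereocentre depends on an untested enantioselective step.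
- Against it: the bond-forming terminus of A2 is a substituted carbon next to a bulky carbamate-protected ring, and a pyran-4-one double bond is a reluctant two-electron partner. A stepwise Mukaiyama–Michael course with loss of silicon is therefore more likely than clean annulation.
- Against it: A1 is a beta-amino ketone, and the strong base needed to make A2 can expel the carbamate nitrogen from the enolate and let it re-add, which would erase the stereocentre the approach is meant to secure.
- Against it: A4 still has to exchange Boc for methyl by deprotection and reductive methylation on a free 7-hydroxyflavone whose C6 is nucleophilic.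
- Comparison: counting the homologation to A1, the preparation of A3, the annulation and the nitrogen adjustment, the sequence is around ten steps against seven, and it builds a benzene ring that 1 already supplies. In return for its stereochemical risk the chosen route offers a single carbon–carbon bond formation on bought rings, a nitrogen that is acylated while the bond is made, and an N-methyl group that falls out of the tether.

Alternative 2: The piperidine is disconnected at C4′–C5′ (after adding a double bond there). This leads back to a flavone that carries on C8 a homoallylic amine with an N-allyl and an N-methyl group. That amine is in turn the product of a three-component Petasis borono-Mannich reaction of the 8-formylflavone A5 with a secondary allylamine and an allylboron reagent.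
- Forward key step: the ammonium salt of the acetylated diene A6 would undergo ring-closing olefin metathesis to the tetrahydropyridine A7. Hydrogenation of C4′=C5′ and removal of the acetate would finish the synthesis.
- For it: ring-closing metathesis to a six-membered ring on a protonated amine is dependable chemistry, so the ring-forming step itself is safer than the C–H arylation proposed here. The flavone is assembled early by routine means.
- Against it: the stereocentre is set not in the metathesis but in the Petasis step. There the neighbouring C7 hydroxyl delivers the allyl group through a boronate and also drives a fast uncatalysed pathway, so control of absolute configuration by an external chiral diol is uncertain.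
- Against it: the product of that step is a free ortho-hydroxybenzylic amine, the most easily scrambled form of C2′.
- Against it: A5 requires formylation of a 7-hydroxy-5-methoxyflavone at C8 in preference to C6, and the final hydrogenation must spare both the C2=C3 bond of the pyranone and the benzylic, allylic C2′–N bond.
- Comparison: flavone synthesis, formylation, Petasis reaction, acetylation, metathesis, hydrogenation and deacetylation come to seven to nine steps, so nothing is saved. The chosen route forms C8–C2′, the ring and the stereocentre in one operation while nitrogen is amide-like, and defers all flavone chemistry until after the only hydride step.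

Alternative 3: Here ring A itself is the retron. All six ring carbons are assembled by a cyclobutenone–alkynyl ether benzannulation around a piperidine that already carries C2′ from the chiral pool.
- Forward key step: the silyloxyalkyne A9, obtained from the N-Boc amino acid A8 by one-carbon homologation of its ester to the ynolate and O-silylation, would be heated with 3-methoxycyclobutenone A10. Electrocyclic opening to a vinylketene, [2+2] addition to the alkyne, a second ring opening and six-electron closure would give the monosilylated resorcinol A11, with the piperidine between the two oxygens and the methoxy group para to it.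
- For it: the regiochemistry follows from the mechanism. The stereocentre takes no part in bond formation and its configuration is bought, which is again a stronger position on stereochemistry than that of the chosen route. The carbamate on nitrogen would later be turned into N-methyl by hydride.
- Against it: A11 is only a protected form of 8. The approach spends a multi-step alkyne synthesis (with an alpha-amino carbonyl stage that can epimerise under the strongly basic homologation), the preparation of the sensitive A10 and a thermal cascade close to the temperature of Boc thermolysis, all to build a benzene ring that is commercially available as 1.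
- Against it: the differentiation of the two oxygens that the benzannulation provides is of no use, because they are equivalent in 8. A8 is also needed in its costlier (R) form.
- Comparison: after A11 the same four steps as here would still follow, giving some eleven steps in all. The chosen route reaches 8 in four steps from 1 and concentrates its risk in one catalytic step.

Key step: step 3

Remark on the chemistry: the sense of induction of the chiral ligand in step 3 cannot be derived from models with confidence. It is assumed that one antipode gives the (R) centre; which one is to be found in the first trial runs, and both antipodes are accessible.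

## Route

Step 1
Reactants: 1 5-methoxybenzene-1,3-diol (5-methoxyresorcinol); 2 piperidine-1-carbonyl chloride
Product: 3 5-methoxy-1,3-phenylene bis(piperidine-1-carboxylate)
Conditions: 2 (2.3 equiv), K2CO3 (3 equiv), MeCN, reflux
Reagents that add atoms: none
Why: O-carbamoylation of the two equivalent phenoxides by a carbamoyl chloride is the standard preparation of aryl N,N-dialkylcarbamates; the ring carbons are not acylated under carbonate conditions.

Step 2
Reactants: 3 5-methoxy-1,3-phenylene bis(piperidine-1-carboxylate); 4 1,2-dibromo-1,1,2,2-tetrachloroethane
Product: 6 2-bromo-5-methoxy-1,3-phenylene bis(piperidine-1-carboxylate), via aryllithium 5 (not isolated)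
Conditions: s-BuLi (1.15 equiv), TMEDA (1.2 equiv), THF, −78 °C, 30 min; then 4 (1.3 equiv), −78 °C → rt
Reagents that add atoms: none
Why: Directed ortho-metalation: the hydrogen between the two O-carbamates is flanked by the strongest cooperating pair of directing groups and should be removed in preference to the hydrogens between a carbamate and the weaker methoxy group; 5 is kept at −78 °C, where the anionic ortho-Fries shift is slow, and is brominated by 4, which collapses to tetrachloroethene and LiBr.

Step 3
Reactants: 6 2-bromo-5-methoxy-1,3-phenylene bis(piperidine-1-carboxylate)
Product: 7 (11aR)-3-methoxy-6-oxo-8,9,10,11-tetrahydro-6H,11aH-pyrido[1,2-c][1,3]benzoxazin-1-yl piperidine-1-carboxylate (the 1,3-benzoxazin-2-one in which C8–C2′ is formed and N1′–C(=O)–O7 is the bridge)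
Conditions: Pd2(dba)3 (2.5 mol %), 1,3-bis[2,2-dimethyl-1-(2-methylphenyl)propyl]imidazolium iodide (single C2-symmetric antipode, carbene precursor, 10 mol %), CsOPiv (30 mol %), Cs2CO3 (1.5 equiv), mesitylene, 140 °C, argon
Reagents that add atoms: none
Why: Proposed new method: zerovalent palladium carrying one bulky chiral ligand should insert into the hindered C8–Br bond, bromide is exchanged for pivalate, and the bound pivalate removes one hydrogen of the carbamate alpha-methylene by concerted metalation–deprotonation (the enantio-determining event) to give a seven-membered palladacycle containing C8, C7, O7, the carbonyl carbon, N1′ and C2′. C(sp2)–C(sp3) reductive elimination with retention at C2′ then forms C8–C2′, so the six-membered oxazinone is closed by extrusion of palladium from the seven-membered metallacycle and not by a polar exo or endo attack. The closest known reaction type is the enantioselective intramolecular C(sp3)–H arylation of aryl bromides under zerovalent palladium/carboxylate catalysis, established for indolines and indanes through six-membered palladacycles and for six-membered rings closed onto cyclopropane C–H bonds through seven-membered ones; C–H bonds alpha to an acylated nitrogen are known to react in the racemic series, but an O-aryl carbamate tether has not been used. The C2′ stereocentre is controlled only by the chiral ligand, which in the metalation transition state must tell apart the two enantiotopic hydrogens of the methylene that is turned towards palladium. Site selectivity on the arene is fixed by the bromine atom between the two carbamates, only the alpha hydrogens of the piperidine can reach the metal, the two carbamates are interchanged by the twofold axis through the brominated carbon and the methoxy-bearing carbon so that either gives the same product, and after ring closure no C–Br bond is left for a second event. The reactive rotamer has the aryl group and nitrogen cis about the O–C(=O) bond, which is not the resting arrangement of an aryl carbamate, so the step needs about 140 °C and a ligand bulky enough for reductive elimination to outrun beta-hydride elimination towards C3′. In 7 the nitrogen lone pair is delocalised into the carbamate, so the new benzylic centre cannot ionise and should keep its configuration.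

Step 4
Reactants: 7 (11aR)-3-methoxy-6-oxo-8,9,10,11-tetrahydro-6H,11aH-pyrido[1,2-c][1,3]benzoxazin-1-yl piperidine-1-carboxylate
Product: 8 5-methoxy-2-[(2R)-1-methylpiperidin-2-yl]benzene-1,3-diol
Conditions: LiAlH4 (5 equiv), THF, 0 °C → reflux; then aq. potassium sodium tartrate, pH 8–9, 0 °C, under argon
Reagents that add atoms: none
Why: Hydride reduction of carbamates: at each carbonyl the aryloxide is expelled first and the formyl carbon left on nitrogen is reduced on to CH3, so the bridge becomes the N-methyl group and frees O7, while the spectator carbamate gives the second phenol and 1-methylpiperidine; no bond to C2′ is touched, so the configuration is kept.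

Step 5
Reactants: 8 5-methoxy-2-[(2R)-1-methylpiperidin-2-yl]benzene-1,3-diol
Product: 10 1-[2,4-dihydroxy-6-methoxy-3-[(2R)-1-methylpiperidin-2-yl]phenyl]ethan-1-one, via difluoroboron chelate 9 (not isolated)
Conditions: Ac2O (1.2 equiv), BF3·OEt2 (5 equiv), CH2Cl2, 0 °C → rt; then K2CO3, MeOH/H2O, rt
Reagents that add atoms: acetic anhydride, CC(=O)OC(C)=O
Why: Friedel–Crafts C-acetylation of a phloroglucinol-type arene; the two free positions of 8 are equivalent, so only one monoacetyl product is possible, and the ketone is captured with the neighbouring hydroxyl as chelate 9, which deactivates the ring towards a second acylation and ties up the carbonyl so that the adjacent methyl ether is not cleaved. The amine is bound to BF3 throughout, which disfavours ionisation at C2′, and the basic methanolysis releases 10 and cleaves any aryl acetate.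

Step 6
Reactants: 10 1-[2,4-dihydroxy-6-methoxy-3-[(2R)-1-methylpiperidin-2-yl]phenyl]ethan-1-one; 11 benzoyl chloride
Product: 13 1-[2,4-dihydroxy-6-methoxy-3-[(2R)-1-methylpiperidin-2-yl]phenyl]-3-phenylpropane-1,3-dione, via trilithium enolate 12 (not isolated)
Conditions: LiN(SiMe3)2 (4.5 equiv), THF, −78 → −10 °C; then 11 (1.05 equiv), −78 °C → rt; aq. NH4Cl
Reagents that add atoms: none
Why: Claisen-type C-acylation of a ketone enolate, the one-flask variant of the Baker–Venkataraman route: in 12 the enolate carbon is the most nucleophilic site, the lithium phenoxides (one of them hindered by two ortho groups) react more slowly on oxygen, and the extra base absorbs the acidic proton of the diketone as it forms. The medium is strongly basic throughout, so the phenol cannot act as a proton source for the amine and C2′ is not at risk.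

Step 7
Reactants: 13 1-[2,4-dihydroxy-6-methoxy-3-[(2R)-1-methylpiperidin-2-yl]phenyl]-3-phenylpropane-1,3-dione
Product: 14 7-hydroxy-5-methoxy-8-[(2R)-1-methylpiperidin-2-yl]-2-phenyl-4H-chromen-4-one
Conditions: AcOH, H2SO4 (1.5 equiv), 60–80 °C; then aq. NaHCO3 to pH 7–8
Reagents that add atoms: none
Why: Acid-catalysed cyclodehydration, the closing stage of the Baker–Venkataraman flavone synthesis: the C8a hydroxyl, the only one ortho to the diketone, adds to the benzoyl carbonyl and water is lost to give the pyranone. The amine is fully protonated and the ring carries two acyl-type substituents, so C2′ should not ionise, and an aryl methyl ether is stable to these conditions.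

## Compound list

1 | 5-methoxybenzene-1,3-diol (5-methoxyresorcinol) | COc1cc(O)cc(O)c1 | starting material
2 | piperidine-1-carbonyl chloride | O=C(Cl)N1CCCCC1 | starting material
3 | 5-methoxy-1,3-phenylene bis(piperidine-1-carboxylate) | COc1cc(OC(=O)N2CCCCC2)cc(OC(=O)N2CCCCC2)c1 | intermediate
4 | 1,2-dibromo-1,1,2,2-tetrachloroethane | BrC(Cl)(Cl)C(Cl)(Cl)Br | starting material
5 | [4-methoxy-2,6-bis(piperidine-1-carbonyloxy)phenyl]lithium | COc1cc(OC(=O)N2CCCCC2)c([Li])c(OC(=O)N2CCCCC2)c1 | intermediate
6 | 2-bromo-5-methoxy-1,3-phenylene bis(piperidine-1-carboxylate) | COc1cc(OC(=O)N2CCCCC2)c(Br)c(OC(=O)N2CCCCC2)c1 | intermediate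
7 | (11aR)-3-methoxy-6-oxo-8,9,10,11-tetrahydro-6H,11aH-pyrido[1,2-c][1,3]benzoxazin-1-yl piperidine-1-carboxylate | COc1cc(OC(=O)N3CCCCC3)c2[C@H]3CCCCN3C(=O)Oc2c1 | intermediate
8 | 5-methoxy-2-[(2R)-1-methylpiperidin-2-yl]benzene-1,3-diol | COc1cc(O)c([C@H]2CCCCN2C)c(O)c1 | intermediate
9 | O,O-difluoroboron chelate of 10 (boron bridging the C8a oxygen and the ketone oxygen) | COc1cc(O)c([C@H]2CCCCN2C)c2O[B-](F)(F)[O+]=C(C)c12 | intermediate
10 | 1-[2,4-dihydroxy-6-methoxy-3-[(2R)-1-methylpiperidin-2-yl]phenyl]ethan-1-one | COc1cc(O)c([C@H]2CCCCN2C)c(O)c1C(C)=O | intermediate
11 | benzoyl chloride | O=C(Cl)c1ccccc1 | starting material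
12 | trilithium salt of 10 (both phenoxides and the methyl ketone enolate) | COc1cc(O[Li])c([C@H]2CCCCN2C)c(O[Li])c1C(=C)O[Li] | intermediate
13 | 1-[2,4-dihydroxy-6-methoxy-3-[(2R)-1-methylpiperidin-2-yl]phenyl]-3-phenylpropane-1,3-dione | COc1cc(O)c([C@H]2CCCCN2C)c(O)c1C(=O)CC(=O)c1ccccc1 | intermediate
14 | 7-hydroxy-5-methoxy-8-[(2R)-1-methylpiperidin-2-yl]-2-phenyl-4H-chromen-4-one | COc1cc(O)c([C@H]2CCCCN2C)c2oc(-c3ccccc3)cc(=O)c12 | target

## Step count and least certain steps

Total step count: 7. Longest linear sequence: 7 steps (1 to 14); 2, 4 and 11 enter as reagent-like building blocks.

Step 3 (key step, proposed new method). Three things may go wrong.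
- The metalation may not take place, because the cis rotamer about O–C(=O) and the seven-membered palladacycle are both uphill, and the arylpalladium bromide would then simply be reduced.
- Beta-hydride elimination from the palladacycle towards C3′ may outrun reductive elimination.
- The discrimination between the enantiotopic alpha hydrogens may be too weak at 140 °C.

Ligand class and carboxylate would be varied first, and 7 is the natural point for raising enantiomeric purity by crystallisation. The fallback uses only established chemistry, sets out from 1 and comes back at 8. 1 is converted with chloromethyl methyl ether and i-Pr2NEt into 1-methoxy-3,5-bis(methoxymethoxy)benzene F1. n-BuLi in THF at 0 °C removes the proton between the two acetal ethers to give [4-methoxy-2,6-bis(methoxymethoxy)phenyl]lithium F2, which MgBr2·OEt2 turns into [4-methoxy-2,6-bis(methoxymethoxy)phenyl]magnesium bromide F3. Commercial 5-chloropentanal and (R)-2-methylpropane-2-sulfinamide are condensed (CuSO4, CH2Cl2) to (R,E)-N-(5-chloropentylidene)-2-methylpropane-2-sulfinamide F4. Addition of F3 to F4 in CH2Cl2/toluene at low temperature, through the magnesium-bridged six-membered transition state typical of this auxiliary, should give (R)-N-[(1R)-5-chloro-1-[4-methoxy-2,6-bis(methoxymethoxy)phenyl]pentyl]-2-methylpropane-2-sulfinamide F5. KN(SiMe3)2 closes the ring by intramolecular N-alkylation to (2R)-1-[(R)-tert-butylsulfinyl]-2-[4-methoxy-2,6-bis(methoxymethoxy)phenyl]piperidine F6. HCl in methanol removes the sulfinyl group and both acetals to give 5-methoxy-2-[(2R)-piperidin-2-yl]benzene-1,3-diol F7. 1,1′-Carbonyldiimidazole joins the nitrogen to one of the two equivalent phenols as (11aR)-1-hydroxy-3-methoxy-8,9,10,11-tetrahydro-6H,11aH-pyrido[1,2-c][1,3]benzoxazin-6-one F8, and LiAlH4 as in step 4 converts F8 into 8.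

Step 2. The aryllithium may undergo anionic ortho-Fries migration of a piperidinecarbonyl group, or s-BuLi may add to a carbamate carbonyl, because a piperidine carbamate is less shielded than the usual diethyl carbamate. The fallback sets out from 3 and comes back at 6. 3 is treated with LiN(i-Pr)2 in THF at −78 °C in the presence of chlorotrimethylsilane, so that 5 is silylated as soon as it forms and no nucleophilic alkyllithium is present. This gives 5-methoxy-2-(trimethylsilyl)-1,3-phenylene bis(piperidine-1-carboxylate) F9. Br2 in CH2Cl2 at low temperature then replaces silicon by bromine at the ipso carbon, which is para to the methoxy group, and gives 6.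

Step 5. The Lewis acid may cleave the methyl ether next to the new ketone, or acylation may spread to oxygen and to the second ring position. In the free-base form the very electron-rich 8 may also lose configuration by reversible opening at C2′ if it is warmed near neutrality. The fallback sets out from 8 and comes back at 10 by a Houben–Hoesch acylation, which replaces the acylium/boron system by a nitrilium electrophile at 0 °C with the amine fully protonated. 8 as its hydrochloride is treated with acetonitrile, ZnCl2 and dry HCl in ether/dioxane to give 1-[2,4-dihydroxy-6-methoxy-3-[(2R)-1-methylpiperidin-2-yl]phenyl]ethan-1-imine F10 as its hydrochloride, which is hydrolysed in warm dilute acid to 10.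

Step 6. O-Benzoylation may compete with C-acylation, the polyanion may be poorly soluble, or a second benzoyl group may be taken up at C3. The fallback is the stepwise Baker–Venkataraman sequence; it sets out from 10 and comes back at 14. 10 is benzoylated on both phenols (11, pyridine, DMAP) to 4-acetyl-5-methoxy-2-[(2R)-1-methylpiperidin-2-yl]-1,3-phenylene dibenzoate F11. KOt-Bu in THF moves the benzoyl group from the C8a oxygen to the methyl ketone carbon and gives 3-hydroxy-5-methoxy-2-[(2R)-1-methylpiperidin-2-yl]-4-(3-oxo-3-phenylpropanoyl)phenyl benzoate F12. Cyclodehydration as in step 7 gives 5-methoxy-8-[(2R)-1-methylpiperidin-2-yl]-4-oxo-2-phenyl-4H-chromen-7-yl benzoate F13, and K2CO3 in methanol removes the benzoate to give 14.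

## Further compounds

F1 | step 3 | 1-methoxy-3,5-bis(methoxymethoxy)benzene | COCOc1cc(OC)cc(OCOC)c1
F2 | step 3 | [4-methoxy-2,6-bis(methoxymethoxy)phenyl]lithium | COCOc1cc(OC)cc(OCOC)c1[Li]
F3 | step 3 | [4-methoxy-2,6-bis(methoxymethoxy)phenyl]magnesium bromide | COCOc1cc(OC)cc(OCOC)c1[Mg]Br
F4 | step 3 | (R,E)-N-(5-chloropentylidene)-2-methylpropane-2-sulfinamide | ClCCCC/C=N/[S@](=O)C(C)(C)C
F5 | step 3 | (R)-N-[(1R)-5-chloro-1-[4-methoxy-2,6-bis(methoxymethoxy)phenyl]pentyl]-2-methylpropane-2-sulfinamide | COCOc1cc(OC)cc(OCOC)c1[C@H](N[S@](=O)C(C)(C)C)CCCCCl
F6 | step 3 | (2R)-1-[(R)-tert-butylsulfinyl]-2-[4-methoxy-2,6-bis(methoxymethoxy)phenyl]piperidine | COCOc1cc(OC)cc(OCOC)c1[C@H]1CCCCN1[S@](=O)C(C)(C)C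
F7 | step 3 | 5-methoxy-2-[(2R)-piperidin-2-yl]benzene-1,3-diol | COc1cc(O)c([C@H]2CCCCN2)c(O)c1
F8 | step 3 | (11aR)-1-hydroxy-3-methoxy-8,9,10,11-tetrahydro-6H,11aH-pyrido[1,2-c][1,3]benzoxazin-6-one | COc1cc(O)c2[C@H]3CCCCN3C(=O)Oc2c1
F9 | step 2 | 5-methoxy-2-(trimethylsilyl)-1,3-phenylene bis(piperidine-1-carboxylate) | COc1cc(OC(=O)N2CCCCC2)c([Si](C)(C)C)c(OC(=O)N2CCCCC2)c1
F10 | step 5 | 1-[2,4-dihydroxy-6-methoxy-3-[(2R)-1-methylpiperidin-2-yl]phenyl]ethan-1-imine | COc1cc(O)c([C@H]2CCCCN2C)c(O)c1C(C)=N
F11 | step 6 | 4-acetyl-5-methoxy-2-[(2R)-1-methylpiperidin-2-yl]-1,3-phenylene dibenzoate | COc1cc(OC(=O)c2ccccc2)c([C@H]2CCCCN2C)c(OC(=O)c2ccccc2)c1C(C)=O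
F12 | step 6 | 3-hydroxy-5-methoxy-2-[(2R)-1-methylpiperidin-2-yl]-4-(3-oxo-3-phenylpropanoyl)phenyl benzoate | COc1cc(OC(=O)c2ccccc2)c([C@H]2CCCCN2C)c(O)c1C(=O)CC(=O)c1ccccc1
F13 | step 6 | 5-methoxy-8-[(2R)-1-methylpiperidin-2-yl]-4-oxo-2-phenyl-4H-chromen-7-yl benzoate | COc1cc(OC(=O)c3ccccc3)c([C@H]2CCCCN2C)c2oc(-c3ccccc3)cc(=O)c12
A1 | alternative 1 | tert-butyl (2R)-2-(4-methoxy-2,4-dioxobutyl)piperidine-1-carboxylate | COC(=O)CC(=O)C[C@H]1CCCCN1C(=O)OC(C)(C)C
A2 | alternative 1 | tert-butyl (2R)-2-[4,4-dimethoxy-2-(trimethylsilyloxy)buta-1,3-dien-1-yl]piperidine-1-carboxylate | COC(OC)=CC(O[Si](C)(C)C)=C[C@H]1CCCCN1C(=O)OC(C)(C)C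
A3 | alternative 1 | 5-(4-methylphenylsulfinyl)-2-phenyl-4H-pyran-4-one | O=c1cc(-c2ccccc2)occ1S(=O)c1ccc(C)cc1
A4 | alternative 1 | tert-butyl (2R)-2-(7-hydroxy-5-methoxy-4-oxo-2-phenyl-4H-chromen-8-yl)piperidine-1-carboxylate | COc1cc(O)c([C@H]2CCCCN2C(=O)OC(C)(C)C)c2oc(-c3ccccc3)cc(=O)c12
A5 | alternative 2 | 7-hydroxy-5-methoxy-4-oxo-2-phenyl-4H-chromene-8-carbaldehyde | COc1cc(O)c(C=O)c2oc(-c3ccccc3)cc(=O)c12
A6 | alternative 2 | 5-methoxy-8-[(1R)-1-[methyl(prop-2-en-1-yl)amino]but-3-en-1-yl]-4-oxo-2-phenyl-4H-chromen-7-yl acetate | COc1cc(OC(C)=O)c([C@H](N(C)CC=C)CC=C)c2oc(-c3ccccc3)cc(=O)c12
A7 | alternative 2 | 5-methoxy-8-[(2R)-1-methyl-1,2,3,6-tetrahydropyridin-2-yl]-4-oxo-2-phenyl-4H-chromen-7-yl acetate | COc1cc(OC(C)=O)c([C@H]2CC=CCN2C)c2oc(-c3ccccc3)cc(=O)c12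
A8 | alternative 3 | (2R)-1-(tert-butoxycarbonyl)piperidine-2-carboxylic acid | OC(=O)[C@H]1CCCCN1C(=O)OC(C)(C)C
A9 | alternative 3 | tert-butyl (2R)-2-{[tri(propan-2-yl)silyl]oxyethynyl}piperidine-1-carboxylate | CC(C)[Si](OC#C[C@H]1CCCCN1C(=O)OC(C)(C)C)(C(C)C)C(C)C
A10 | alternative 3 | 3-methoxycyclobut-2-en-1-one | COC1=CC(=O)C1
A11 | alternative 3 | tert-butyl (2R)-2-[2-hydroxy-4-methoxy-6-{[tri(propan-2-yl)silyl]oxy}phenyl]piperidine-1-carboxylate | COc1cc(O)c([C@H]2CCCCN2C(=O)OC(C)(C)C)c(O[Si](C(C)C)(C(C)C)C(C)C)c1
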